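(The numbers are those of an exercise, and the outcome is calculated.)

A solution cannot hold more than 0.052 M of electrophile, yet 0.084 M of solid electrophile is charged, so part of the charge has to wait as crystals.

    electrophile + nucleophile → acid set free + target (k1 = 0.020 M⁻¹ min⁻¹)
    nucleophile + acid set free ⇌ protonated nucleophile, settled at all times (K2 = 2.2 × 10⁵ M⁻¹)
    acid set free + free base ⇌ salt of the base (K3 = 5900 M⁻¹, k3 = 0.69 M⁻¹ min⁻¹)
    solid electrophile ⇌ electrophile, rate k4*(cs4 - [electrophile]) while solid is left; crystals form when [electrophile] > cs4 (cs4 = 0.052 M, k4 = 0.022 min⁻¹)
    2 electrophile → homo dimer (k5 = 0.0052 M⁻¹ min⁻¹)
    electrophile + acid set free → side product (k6 = 0.0050 M⁻¹ min⁻¹)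

in all of them: solid electrophile 0.084 M; protonated nucleophile 2.00 equiv; time 10 d
- birch: free base 3.00 equiv
- elm: free base 4.50 equiv
- cedar: free base 6.80 equiv

- percent here means solid electrophile units held: one homo dimer counts as two
- a step written with two of one species runs at k times the square of its concentration and takes two of it each time
- solid electrophile is a solid; its amount is given per volume of the solution
- at the start none of the solid electrophile is in solution
- what has only dissolved of solid electrophile counts as not reacted
- run time (birch): 10 d

- part of the solid electrophile that has reacted (what has only dissolved counts as not reacted) at the end, birch
- part of the solid electrophile that has reacted (what has only dissolved counts as not reacted) at the end, elm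
- part of the solid electrophile that has reacted (what has only dissolved counts as not reacted) at the end, cedar
- what raising the equivalents of free base from its lowest to its highest value here does to the part of the solid electrophile that has reacted (what has only dissolved counts as not reacted) (changes below 5 percentage points count as none) (no change / it falls / it rises)

A ladder of times, reckoned by hand, runs as follows. Dissolution has a time of 45.5 min, while electrophile at its solubility of 0.052 M has a first half-life by dimerisation of 1.28 d, so the solution fills long before it empties. At 0.052 M, dimerisation runs as a zero-order stretch at 2.81 × 10⁻⁵ M min⁻¹, and on its own it needs 0.790 d to take the charge above solubility, less than the run of 10 d.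

The second-order tail follows, and the small thing worth computing is what it leaves. Dimerisation on its own leaves 7.58% of the charge at the end; this share, with every other sink ignored, is the dimer remainder. Free base does not enter this sum, and the recipes share one charge, so the number stands for each. Electrophile taken by the nucleophile or the acid set free comes on top of this sum, so the reckoning commits to 92.4% reacted or somewhat more, as an estimate and not a strict bound, the lag of dissolving being left out of it. The hand reckoning stops at this estimate, since the amount of free nucleophile is not reckoned here.

The forecast stands higher than this estimate, with 97.3%, 98.7% and 99.3% and the trend "no change", holding that “every run ends nearly complete and extra base adds only a point or two”.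

| flask | free base | forecast | simulation | electrophile left |
|---|---|---|---|---|
| birch | 3.00 equiv | 97.3% | 98.5% | 1.45% |
| elm | 4.50 equiv | 98.7% | 99.2% | 0.811% |
| cedar | 6.80 equiv | 99.3% | 99.6% | 0.370% |

The simulation gives the trend "no change", a change of 1.1 percentage points, and the forecast is right. The elm answer has moved by 5 points at a run time of 4.92 d with all amounts held, or at a charge of 0.0353 M with the equivalents and the time held, and a run showing that would stand apart from the forecast's 98.7%. In birch the electrophile left, 1.45%, lies under the dimer remainder of 7.58%, by a factor of 5.23, with target at 33.2% beside homo dimer at 65.2%.

The neighbour of elm with 0.034 M of solid electrophile lies under the solubility, so its remainder starts from the charge itself and comes to 16.4%, an estimate of 83.6% reacted or somewhat more. The computed flask keeps 6.2% and reaches 93.8%.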